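**In the flask.** At the reading, 25 h in winter and 75 h in summer, the substrate should be gone. The east run fell to 16.1% of it by 4.00 h, a mean time constant τ of 2.19 h, so winter's reading comes at 11.4 τ. Target and other capture product will then hold the substrate.

in all of them: substrate 0.30 M
- east: first nucleophile 0.27 M; solid second nucleophile 0.66 M; run made earlier
- summer: first nucleophile 0.270 M; solid second nucleophile 0.330 M; time 75 h
- winter: first nucleophile 0.270 M; solid second nucleophile 0.330 M; time 25 h

east run (percent of the substrate charged)

| time / h | intermediate / % | substrate / % | target / % | other capture product / % |
|---|---|---|---|---|
| 1.00 | 0 | 64.8 | 22.6 | 12.9 |
| 2.00 | 1.2 | 40.1 | 35.3 | 25.7 |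
| 3.00 | 1.8 | 25.5 | 38.8 | 37.1 |
| 4.00 | 0 | 16.1 | 41.7 | 42.7 |
| 5.00 | 0 | 7.5 | 42.6 | 47.7 |

(standard deviation of a reading: 1 percentage point)

1. which of these there is most of at the end, counted by the substrate in it, summer (substrate / other capture product / intermediate / target)
2. which of these there is most of at the end, counted by the substrate in it, winter (substrate / other capture product / intermediate / target)
3. the largest of these amounts at the end, in percent of the substrate charged, summer
4. the largest of these amounts at the end, in percent of the substrate charged, winter

- solid second nucleophile is a solid; its amount is given per volume of the solution
- the earlier runs were read with a standard deviation of 1 percentage point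
- reactions considered so far: solid second nucleophile <-> second nucleophile; substrate -> intermediate; second nucleophile + intermediate -> other capture product; first nucleophile + intermediate -> target
- at the start none of the solid second nucleophile is in solution

**Coming split.** Replacing the late curve by its mean: between 3.00 h and 5.00 h, east's readings put 73.6% of new product into other capture product. Giving east's last 7.5% of substrate that share brings other capture product to 53.2%.

**Solid cover.** Each other capture product takes one second nucleophile, so that share calls for 0.160 M. The cover C is 2.07 in summer and winter: the solid charged over that call. With C above 1, solid second nucleophile is not the limiting reagent; C does not tell how the split between the two products moves with that charge.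

**The forecast.** It names other capture product in summer and other capture product in winter, at 54% in each, within 50% to 59%, slightly above the 53.2% reckoned here. Its ground: “Both new runs therefore reach the same end point unless something slow and unseen follows”.

**The result.** Other capture product leads in both flasks, at 54.9% in summer and 54.9% in winter.

    solid second nucleophile ⇌ second nucleophile, rate k1*(cs1 - [second nucleophile]) while solid is left; crystals form when [second nucleophile] > cs1 (solubility = 0.280 M, k = 1.50 × 10⁻⁴ /s)
    substrate → intermediate (k = 1.30 × 10⁻⁴ /s)
    second nucleophile + intermediate → other capture product (k = 0.0640 /M/s)
    first nucleophile + intermediate → target (k = 0.0270 /M/s)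

**Neighbour flask.** Summer's simulated share makes the call 0.165 M and C 2.00, with 0.165 M of second nucleophile still dissolved at 75.0 h. The neighbour of summer with 0.13 M of solid second nucleophile has C of 0.812, so its charge caps other capture product at 43.3% of the substrate. That flask gives 38.8% of other capture product, and target leads it with 61.2%.

The readings are simulated for substances that don't exist; scatter was added.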